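**Plan**

- Retrosynthesis: the C3–O angelate ester is cut first, then the aryl–acetyl bond at C5 (back to an aryl bromide through a 1-ethoxyvinyl group), then the C=CH2 bond of the isopropenyl group (back to a methyl ketone), and last the C2–C3 bond of the dihydrofuran ring.
- Enabling feature: C3 is a benzylic carbinol carbon on C3a, and C2 carries O1 plus a carbon that can stand at the ketone level. C2–C3 is therefore the bond of an aldol between an aryl aldehyde and the α-carbon of an aryloxyacetone held ortho to it through C7a.
- Forward: the benzene ring (ring A) is bought with its three oxygens. Bromination at C5 and O-acetonylation give the keto aldehyde, the aldol closes the dihydrofuran ring (ring B), and silylation, Stille coupling, methylenation, desilylation, angeloylation and enol ether hydrolysis finish the periphery.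
- Stereochemistry: C2 and C3 are both set in the ring closure by (S)-proline (cis; 2S,3R in the ketone, 2R,3R once acetyl has become isopropenyl, a change of priority only). Later steps are non-basic at C2 and non-ionising at C3, and the Z alkene is bought as angelic acid.

Key step: step 3

Assumption: the sense of induction in step 3 is taken from the accepted hydrogen-bonded enamine transition-state model for proline aldol reactions; should the aldol product prove to be the mirror image, (R)-proline would be used with no other change.

**Route**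

Step 1
Reactants: 1 2-hydroxy-3,4-dimethoxybenzaldehyde
Product: 2 5-bromo-2-hydroxy-3,4-dimethoxybenzaldehyde
Conditions: NBS, MeCN, 0 °C to rt
Reagents that add atoms: N-bromosuccinimide, O=C1CCC(=O)N1Br
Why: Electrophilic aromatic bromination; the phenol directs para to C5, which is also ortho to the 4-methoxy group, whereas the only other free position lies next to the deactivating formyl group.

Step 2
Reactants: 2 5-bromo-2-hydroxy-3,4-dimethoxybenzaldehyde; 3 chloroacetone
Product: 4 5-bromo-3,4-dimethoxy-2-(2-oxopropoxy)benzaldehyde
Conditions: K2CO3, DMF, 0 °C to rt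
Reagents that add atoms: none
Why: Williamson ether synthesis; the phenoxide displaces chloride from the activated α-chloro ketone, and a weak base at room temperature should keep the product from condensing onto its own aldehyde (Rap–Stoermer-type benzofuran formation).

Step 3
Reactants: 4 5-bromo-3,4-dimethoxy-2-(2-oxopropoxy)benzaldehyde
Product: 5 1-[(2S,3R)-5-bromo-3-hydroxy-6,7-dimethoxy-2,3-dihydro-1-benzofuran-2-yl]ethan-1-one
Conditions: (S)-proline (30 mol %), DMF, rt
Reagents that add atoms: none
Why: (S)-Proline condenses with the methyl ketone of 4 to give the E enamine on the oxygen-bearing CH2 side; its α-carbon (the future C2) adds to the ortho formyl carbon (the future C3) while the carboxylic acid hydrogen-bonds to the aldehyde oxygen, and hydrolysis of the iminium ion releases 5 and the catalyst. The closest known reaction is the proline-catalysed direct intramolecular aldol reaction of O-acetonyl salicylaldehydes to cis-2-acyl-2,3-dihydrobenzofuran-3-ols, a relative of the 6-enolexo aldolisations of dicarbonyl compounds. The dihydrofuran ring closes in the 5-(enolexo)-exo-trig mode, favoured over reaction through the methyl-side enamine, which would need a seven-membered ring. C3 is set by the aldehyde face that the hydrogen bond to the carboxyl group of the anti enamine exposes, and C2 by the enamine face on which that carboxyl group sits; because the aldehyde oxygen must lie on the carboxyl side, next to the carbon that becomes the acetyl group, hydroxyl and acetyl should end up cis, and with (S)-proline the model leads to (2S,3R). The step needs regioselectivity between the two enamines, cis selectivity and survival of the aldol without loss of water to the aromatic benzofuran: the aryloxy group and the five-membered closure secure the first, the hydrogen-bonded bicyclic transition state the second and the base-free medium at room temperature the third, while bromine at C5 in place of acetyl leaves a single ketone for enamine formation.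

Step 4
Reactants: 5 1-[(2S,3R)-5-bromo-3-hydroxy-6,7-dimethoxy-2,3-dihydro-1-benzofuran-2-yl]ethan-1-one
Product: 6 1-[(2S,3R)-5-bromo-3-{[tert-butyl(dimethyl)silyl]oxy}-6,7-dimethoxy-2,3-dihydro-1-benzofuran-2-yl]ethan-1-one
Conditions: TBSOTf, 2,6-lutidine, CH2Cl2, −78 °C
Reagents that add atoms: tert-butyldimethylsilyl trifluoromethanesulfonate, CC(C)(C)[Si](C)(C)OS(=O)(=O)C(F)(F)F
Why: Silyl ether protection with the silyl triflate and a hindered pyridine base at low temperature should cap the aldol hydroxyl before retro-aldol, epimerisation at C2 or elimination to the benzofuran can set in; no stereocentre is touched.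

Step 5
Reactants: 6 1-[(2S,3R)-5-bromo-3-{[tert-butyl(dimethyl)silyl]oxy}-6,7-dimethoxy-2,3-dihydro-1-benzofuran-2-yl]ethan-1-one; 7 tributyl(1-ethoxyethenyl)stannane
Product: 8 1-[(2S,3R)-3-{[tert-butyl(dimethyl)silyl]oxy}-5-(1-ethoxyethenyl)-6,7-dimethoxy-2,3-dihydro-1-benzofuran-2-yl]ethan-1-one
Conditions: Pd(PPh3)4 (5 mol %), toluene, 100 °C; Et3N-treated SiO2
Reagents that add atoms: none
Why: Stille coupling (oxidative addition of zerovalent palladium into the aryl bromide, transmetalation of the 1-ethoxyvinyl group, reductive elimination) installs the masked acetyl group under neutral, base-free conditions that leave the epimerisable ketone and the silyl ether alone, and it is placed here so that palladium never meets the allylic aryl ether or the angelate of later intermediates.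

Step 6
Reactants: 8 1-[(2S,3R)-3-{[tert-butyl(dimethyl)silyl]oxy}-5-(1-ethoxyethenyl)-6,7-dimethoxy-2,3-dihydro-1-benzofuran-2-yl]ethan-1-one
Product: 9 tert-butyl{[(2R,3R)-5-(1-ethoxyethenyl)-6,7-dimethoxy-2-(prop-1-en-2-yl)-2,3-dihydro-1-benzofuran-3-yl]oxy}dimethylsilane
Conditions: Cp2TiMe2 (3 equiv), toluene/THF, 65 °C, dark
Reagents that add atoms: dimethyltitanocene (Cp2TiMe2), C[Ti](C)(C1C=CC=C1)C1C=CC=C1
Why: Petasis methylenation; the non-basic titanium methylidene formed on heating should convert the enolisable α-aryloxy ketone into the isopropenyl group without epimerising C2, while the enol ether, inert to the carbene, keeps the future aryl ketone masked so that only one carbonyl group is methylenated.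

Step 7
Reactants: 9 tert-butyl{[(2R,3R)-5-(1-ethoxyethenyl)-6,7-dimethoxy-2-(prop-1-en-2-yl)-2,3-dihydro-1-benzofuran-3-yl]oxy}dimethylsilane
Product: 10 (2R,3R)-5-(1-ethoxyethenyl)-6,7-dimethoxy-2-(prop-1-en-2-yl)-2,3-dihydro-1-benzofuran-3-ol
Conditions: Bu4NF, THF, 0 °C to rt; NaHCO3 work-up
Reagents that add atoms: none
Why: Fluoride-mediated desilylation; the substrate now carries no carbonyl group, so the basic fluoride can cause neither elimination nor epimerisation, and the acid-sensitive enol ether is untouched.

Step 8
Reactants: 10 (2R,3R)-5-(1-ethoxyethenyl)-6,7-dimethoxy-2-(prop-1-en-2-yl)-2,3-dihydro-1-benzofuran-3-ol; 11 angelic acid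
Product: 13 (2R,3R)-5-(1-ethoxyethenyl)-6,7-dimethoxy-2-(prop-1-en-2-yl)-2,3-dihydro-1-benzofuran-3-yl (2Z)-2-methylbut-2-enoate, via angelic 2,4,6-trichlorobenzoic anhydride 12 (not isolated)
Conditions: 11, 2,4,6-trichlorobenzoyl chloride, Et3N, toluene, rt; then 10, Et3N (excess), toluene, 75 °C
Reagents that add atoms: 2,4,6-trichlorobenzoyl chloride, O=C(Cl)c1c(Cl)cc(Cl)cc1Cl (its aroyl group is held in 12 only and does not enter 13)
Why: Yamaguchi-type mixed-anhydride esterification run without a nucleophilic catalyst; the alcohol attacks the unhindered angeloyl carbonyl of 12 with retention at C3, omission of DMAP avoids the conjugate addition–elimination that turns angelates into tiglates, and excess Et3N buffers the liberated acid so that the enol ether and the benzylic C3–O bond should survive.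

Step 9
Reactants: 13 (2R,3R)-5-(1-ethoxyethenyl)-6,7-dimethoxy-2-(prop-1-en-2-yl)-2,3-dihydro-1-benzofuran-3-yl (2Z)-2-methylbut-2-enoate
Product: 14 (2R,3R)-5-acetyl-6,7-dimethoxy-2-(prop-1-en-2-yl)-2,3-dihydro-1-benzofuran-3-yl (2Z)-2-methylbut-2-enoate
Conditions: 0.1 M aq HCl, THF, 0 °C; NaHCO3 quench
Reagents that add atoms: water, O
Why: Acid-catalysed enol ether hydrolysis (protonation at the terminal carbon, collapse of the hemiketal) of an α-aryl enol ether is far faster than ionisation of the benzylic angelate or isomerisation of either alkene, so brief cold dilute acid should unmask the C5 acetyl group alone.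

**Compound list**

1 | 2-hydroxy-3,4-dimethoxybenzaldehyde | COc1ccc(C=O)c(O)c1OC | starting material
2 | 5-bromo-2-hydroxy-3,4-dimethoxybenzaldehyde | COc1c(Br)cc(C=O)c(O)c1OC | intermediate
3 | chloroacetone (1-chloropropan-2-one) | CC(=O)CCl | starting material
4 | 5-bromo-3,4-dimethoxy-2-(2-oxopropoxy)benzaldehyde | CC(=O)COc1c(C=O)cc(Br)c(OC)c1OC | intermediate
5 | 1-[(2S,3R)-5-bromo-3-hydroxy-6,7-dimethoxy-2,3-dihydro-1-benzofuran-2-yl]ethan-1-one | CC(=O)[C@H]1Oc2c(cc(Br)c(OC)c2OC)[C@H]1O | intermediate
6 | 1-[(2S,3R)-5-bromo-3-{[tert-butyl(dimethyl)silyl]oxy}-6,7-dimethoxy-2,3-dihydro-1-benzofuran-2-yl]ethan-1-one | CC(=O)[C@H]1Oc2c(cc(Br)c(OC)c2OC)[C@H]1O[Si](C)(C)C(C)(C)C | intermediate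
7 | tributyl(1-ethoxyethenyl)stannane | CCCC[Sn](CCCC)(CCCC)C(=C)OCC | starting material
8 | 1-[(2S,3R)-3-{[tert-butyl(dimethyl)silyl]oxy}-5-(1-ethoxyethenyl)-6,7-dimethoxy-2,3-dihydro-1-benzofuran-2-yl]ethan-1-one | CC(=O)[C@H]1Oc2c(cc(C(=C)OCC)c(OC)c2OC)[C@H]1O[Si](C)(C)C(C)(C)C | intermediate
9 | tert-butyl{[(2R,3R)-5-(1-ethoxyethenyl)-6,7-dimethoxy-2-(prop-1-en-2-yl)-2,3-dihydro-1-benzofuran-3-yl]oxy}dimethylsilane | C=C(C)[C@H]1Oc2c(cc(C(=C)OCC)c(OC)c2OC)[C@H]1O[Si](C)(C)C(C)(C)C | intermediate
10 | (2R,3R)-5-(1-ethoxyethenyl)-6,7-dimethoxy-2-(prop-1-en-2-yl)-2,3-dihydro-1-benzofuran-3-ol | C=C(C)[C@H]1Oc2c(cc(C(=C)OCC)c(OC)c2OC)[C@H]1O | intermediate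
11 | angelic acid, (2Z)-2-methylbut-2-enoic acid | C/C=C(/C)C(=O)O | starting material
12 | angelic 2,4,6-trichlorobenzoic anhydride, (2Z)-2-methylbut-2-enoic 2,4,6-trichlorobenzoic anhydride | C/C=C(/C)C(=O)OC(=O)c1c(Cl)cc(Cl)cc1Cl | intermediate
13 | (2R,3R)-5-(1-ethoxyethenyl)-6,7-dimethoxy-2-(prop-1-en-2-yl)-2,3-dihydro-1-benzofuran-3-yl (2Z)-2-methylbut-2-enoate | C=C(C)[C@H]1Oc2c(cc(C(=C)OCC)c(OC)c2OC)[C@H]1OC(=O)/C(C)=C\C | intermediate
14 | (2R,3R)-5-acetyl-6,7-dimethoxy-2-(prop-1-en-2-yl)-2,3-dihydro-1-benzofuran-3-yl (2Z)-2-methylbut-2-enoate | C=C(C)[C@H]1Oc2c(cc(C(C)=O)c(OC)c2OC)[C@H]1OC(=O)/C(C)=C\C | target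

**Summary**

Total step count: 9. Longest linear sequence: 9 steps, from 1 to 14.

**Steps most likely to fail**

Step 3. Facial discrimination in the enamine addition may be incomplete, and retro-aldol equilibration or loss of water to the aromatic benzofuran may erode the cis and enantiomeric purity. The fallback moves the source of absolute configuration from the catalyst to an enzyme. It sets out from 4, which is closed with racemic proline under the same conditions to the racemic cis aldol rac-1-[(2S,3R)-5-bromo-3-hydroxy-6,7-dimethoxy-2,3-dihydro-1-benzofuran-2-yl]ethan-1-one F1. This is submitted to lipase-catalysed kinetic resolution (Candida antarctica lipase B or Burkholderia cepacia lipase, vinyl acetate, MTBE, rt). By analogy with the acylation of 1-indanol-type benzylic alcohols, the enzyme should acetylate the (3S) carbinol of the unwanted enantiomer to (2R,3S)-2-acetyl-5-bromo-6,7-dimethoxy-2,3-dihydro-1-benzofuran-3-yl acetate F2 and leave the (2S,3R) alcohol untouched. After chromatographic separation the route is rejoined at 5. The same resolution could be applied to scalemic 5 from step 3.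

Step 8. The angeloyl unit may isomerise from Z to E during activation or acyl transfer, and acylation of the hindered cis alcohol may be slow enough for ionisation at C3 to compete. The fallback builds the Z alkene on the substrate and never handles an activated angelic acid. It sets out from 10, which is esterified (DCC, DMAP, CH2Cl2, 0 °C) with 2-[bis(2,2,2-trifluoroethoxy)phosphoryl]propanoic acid, obtained by saponification of its commercial methyl ester. This gives (2R,3R)-5-(1-ethoxyethenyl)-6,7-dimethoxy-2-(prop-1-en-2-yl)-2,3-dihydro-1-benzofuran-3-yl 2-[bis(2,2,2-trifluoroethoxy)phosphoryl]propanoate F3, a mixture at the phosphonate carbon. Still–Gennari olefination with acetaldehyde (KN(SiMe3)2, 18-crown-6, THF, −78 °C) should then give the Z-trisubstituted enoate, and the route is rejoined at 13. The intermediate carries no ketone at this stage, so the strong base has no competing enolisable site.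

Step 6. Prolonged heating may cause β-elimination of the silyloxy group or epimerisation at C2, or the hindered ketone may be methylenated only sluggishly. The fallback is a two-stage Peterson olefination and sets out from 8. Addition of Me3SiCH2MgCl premixed with CeCl3 (THF, −78 °C), a non-basic organocerium reagent, should give 2-[(2S,3R)-3-{[tert-butyl(dimethyl)silyl]oxy}-5-(1-ethoxyethenyl)-6,7-dimethoxy-2,3-dihydro-1-benzofuran-2-yl]-1-(trimethylsilyl)propan-2-ol F4, a mixture at the new carbinol carbon. Syn elimination with KH (THF, 0 °C) then forms the 1,1-disubstituted alkene, and the route is rejoined at 9. The basic elimination is chosen over the acidic one because of the enol ether.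

**Further compounds**

F1 | step 3 | rac-1-[(2S,3R)-5-bromo-3-hydroxy-6,7-dimethoxy-2,3-dihydro-1-benzofuran-2-yl]ethan-1-one (racemate, one enantiomer drawn) | CC(=O)[C@H]1Oc2c(cc(Br)c(OC)c2OC)[C@H]1O
F2 | step 3 | (2R,3S)-2-acetyl-5-bromo-6,7-dimethoxy-2,3-dihydro-1-benzofuran-3-yl acetate | CC(=O)[C@@H]1Oc2c(cc(Br)c(OC)c2OC)[C@@H]1OC(C)=O
F3 | step 8 | (2R,3R)-5-(1-ethoxyethenyl)-6,7-dimethoxy-2-(prop-1-en-2-yl)-2,3-dihydro-1-benzofuran-3-yl 2-[bis(2,2,2-trifluoroethoxy)phosphoryl]propanoate | C=C(C)[C@H]1Oc2c(cc(C(=C)OCC)c(OC)c2OC)[C@H]1OC(=O)C(C)P(=O)(OCC(F)(F)F)OCC(F)(F)F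
F4 | step 6 | 2-[(2S,3R)-3-{[tert-butyl(dimethyl)silyl]oxy}-5-(1-ethoxyethenyl)-6,7-dimethoxy-2,3-dihydro-1-benzofuran-2-yl]-1-(trimethylsilyl)propan-2-ol | C[Si](C)(C)CC(C)(O)[C@H]1Oc2c(cc(C(=C)OCC)c(OC)c2OC)[C@H]1O[Si](C)(C)C(C)(C)C
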